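The pitfall in repeating these flasks is to take the plateau in first product as a yield that more coupling partner can raise. With substrate at 20 mM, the readings fall from 25.3% at 20 mM of partner to 2.2% at 44 mM.

| setting | zeta | delta | epsilon | eta | Tuesday's | Wednesday's | Thursday's |
|---|---|---|---|---|---|---|---|
| substrate | 20 mM | 20 mM | 20 mM | 10 mM | 20 mM | 20 mM | 20 mM (fed, over 40 h) |
| coupling partner | 20 mM | 28 mM | 44 mM | 20 mM | 20.0 mM (fed, over 40 h) | 20.0 mM | 20.0 mM |
| remark | run made earlier | run made earlier | run made earlier | run made earlier | all else is in the flask from the start; the feed brings no volume worth counting | everything together at the start | all else is in the flask from the start; the feed brings no volume worth counting |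
| time |  |  |  |  | 50 h | 50 h | 50 h |

| run | time / h | first product / % | substrate / % |
|---|---|---|---|
| zeta | 10.0 | 25.4 | 22.1 |
| zeta | 20.0 | 23.9 | 18.7 |
| zeta | 30.0 | 24.5 | 17.6 |
| zeta | 40.0 | 25.3 | 17.1 |
| zeta | 48.0 | 25.3 | 16.2 |
| delta | 5.00 | 24.5 | 19.7 |
| delta | 15.0 | 18.8 | 9.5 |
| delta | 30.0 | 17.8 | 7.7 |
| delta | 40.0 | 17.3 | 8.1 |
| delta | 60.0 | 17.0 | 6.1 |
| epsilon | 5.00 | 16.1 | 7.9 |
| epsilon | 15.0 | 4.9 | 1.7 |
| epsilon | 30.0 | 3.6 | 1.1 |
| epsilon | 40.0 | 2.5 | 1.3 |
| epsilon | 60.0 | 2.2 | 0.5 |
| eta | 5.00 | 27.0 | 24.7 |
| eta | 10.0 | 20.0 | 11.9 |
| eta | 15.0 | 15.4 | 8.3 |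
| eta | 30.0 | 10.4 | 5.1 |
| eta | 60.0 | 8.5 | 3.9 |

(each reading ± 0.5 percentage points)
1. the flask that comes out highest in amount of first product, in percent of the substrate charged, or "all alike" when all lie within 1.5 percentage points (Tuesday's / Wednesday's / Thursday's / all alike)
2. first product at the end, in percent of the substrate charged, Tuesday's
3. first product at the end, in percent of the substrate charged, Wednesday's
4. first product at the end, in percent of the substrate charged, Thursday's
- the numbers in the tables scatter by 0.5 percentage points (one standard deviation)

So I watch r = c(coupling partner)/c(substrate), and I read the plateau slope s, the points of first product lost per unit of r at 20 mM of substrate, from the zeta and epsilon readings: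

s = (25.3% − 2.2%) / (2.20 − 1.00) = 19 percentage points

The delta run checks it: the line gives 17.6% and the reading is 17.0%. Wednesday's has zeta's recipe, so I expect about 25.3%.

In Thursday's, partner per substrate delivered so far falls through epsilon's ratio at

t = 18.2 h, a fraction 0.455 of the feed.

Taking epsilon's plateau before that and the mean of the two plateaus after it gives

8.50%

That mean is my weak link, since r goes as the inverse of the fed fraction. Integrating the line along the feed gives

10.1%

Tuesday's r stays below 1.00 until 40 h, outside the runs, so I give it no number.

The forecast says 31%, 25.2% and 21% for Tuesday's, Wednesday's and Thursday's, with Tuesday's highest; for Thursday's, “fed substrate sees accumulated product competing for partner”.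

The flasks give 20.9%, 24.5% and 12.9%, so Wednesday's is highest.

    crystals ⇌ by-product, rate k1*(cs1 - [by-product]) while solid is left; crystals form when [by-product] > cs1 (solubility = 0.280 mM, k = 0.630 h⁻¹)
    substrate + coupling partner → first product + by-product (k = 16.0 L mol⁻¹ h⁻¹)
    substrate + by-product → side product (k = 21.0 L mol⁻¹ h⁻¹)
    coupling partner + first product → double product + by-product (k = 22.0 L mol⁻¹ h⁻¹)
    coupling partner + double product → tris adduct + by-product (k = 16.0 L mol⁻¹ h⁻¹)
    coupling partner + tris adduct → tetra adduct + by-product (k = 0.950 L mol⁻¹ h⁻¹)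

Wednesday's lies 0.80 points below what I expected, and Thursday's 2.8 points above my reckoning. Wednesday's has stopped in first product, though not as a flask. In Wednesday's, coupling partner, the limiting reagent, stands at 0% of its own charge at 50.0 h. At 500 h Wednesday's first product still stands at 24.5%, while its substrate goes from 16.0% to 1.25%, its side product from 27.3% to 42.1%, and its crystals from 14.3 mM to 11.3 mM.

In a further flask like Wednesday's but with substrate at 12 mM and partner at 20.0 mM, r is 1.67 and the slope, though read at 20 mM of substrate, gives 12.5%. That further flask computes to 14.2%.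

The runs stem from a simulated flask with made-up constants; scatter was added.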